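**Plan**

1. Retrosynthetic cuts (pterocarpan numbering): (a) the ring A bond C4–CH= of the dimethylchromene, opened to an O-(1,1-dimethylpropargyl) ether at the isoflavone oxidation level; (b) O11–C11a, back to a 2'-hydroxyisoflavan-4-ol and hence to the isoflavone; (c) the bond from C6a to ring D, undone as a 1,2-aryl shift to a chalcone, which is cut at C6–C6a into a ring A acetophenone and a ring D aldehyde; (d) the ring D pyran, back to 2,4-dihydroxybenzaldehyde and 3-methylbut-2-enal.
2. Forward order: ring D pyran first (chromene, epoxide, (R)-chromanol), then the chalcone, the aryl shift that closes the 4-pyranone, debenzylation, propargylation at O7, thermal closure of the ring A chromene, and last the reduction and closure of the dihydrofuran ring.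
3. Feature that makes the key event possible: in the isoflavone the 4-pyranone fused to ring A fixes the C7=C8 bond (as in a 2-naphthyl ether), so the O7–C(CH3)2–C≡CH unit can reach only C8, the carbon between O7 and the ring oxygen O1 (C4 of the target). The C4 carbonyl is the helper: it is later reduced and leaves as water when O11–C11a forms.
4. Stereochemistry: the ring D carbinol comes from a Jacobsen–Katsuki epoxidation with the (R,R)-salen ligand and hydride opening at the benzylic carbon. C6a and C11a come from a transfer hydrogenation with dynamic kinetic resolution using RuCl[(R,R)-TsDPEN](p-cymene), followed by a stereoconvergent cis ring closure through the C11a benzylic cation.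

Key step: step 10

Assumption: the SMILES is read as the (6aR,11aR) cis-pterocarpan with an (R)-carbinol; the sense of induction of both (R,R)-ligands is taken from the accepted models for 2,2-dimethylchromenes and aryl ketones, and the antipodal ligand would be used if an assay showed the opposite. Isoflavone numbering is used for compounds 11 to 19.

**Step 1**
Reactants: 1 2,4-dihydroxybenzaldehyde; 2 3-methylbut-2-enal
Product: 3 5-hydroxy-2,2-dimethyl-2H-chromene-6-carbaldehyde
Conditions: pyridine, 140 °C, sealed tube
Reagents that add atoms: none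
Why: Chromene annulation of a phenol with an enal (aldol-type attack of the ring carbon between the two hydroxyls, loss of water to an ortho-quinone methide, oxa-6π electrocyclisation), in which the 2-OH stays hydrogen-bonded to the formyl group so that only the 4-OH closes the ring and the angular 5-hydroxychromene should result.

**Step 2**
Reactants: 3 5-hydroxy-2,2-dimethyl-2H-chromene-6-carbaldehyde
Product: 4 5-(benzyloxy)-2,2-dimethyl-2H-chromene-6-carbaldehyde
Conditions: BnBr, K2CO3, DMF, 60 °C
Reagents that add atoms: benzyl bromide, BrCc1ccccc1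
Why: Williamson ether synthesis on the chelated phenol, which needs a dipolar solvent and warming but has no competing nucleophile.

**Step 3**
Reactants: 4 5-(benzyloxy)-2,2-dimethyl-2H-chromene-6-carbaldehyde
Product: 5 (3R,4R)-5-(benzyloxy)-3,4-epoxy-2,2-dimethyl-3,4-dihydro-2H-chromene-6-carbaldehyde
Conditions: (R,R)-(salen)MnCl [Jacobsen catalyst; salen = N,N'-bis(3,5-di-tert-butylsalicylidene)cyclohexane-1,2-diamine dianion] (5 mol %), 4-phenylpyridine N-oxide, aq NaOCl buffered to pH 11.3, CH2Cl2, 0 °C
Reagents that add atoms: sodium hypochlorite, [Na+].[O-]Cl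
Why: Jacobsen–Katsuki epoxidation of a cis-disubstituted 2,2-dimethylchromene, the best substrate class for this catalyst, in which the (R,R)-ligand should direct oxygen transfer to the face that gives the (3R,4R)-epoxide while the electron-poor aryl aldehyde is left alone by buffered hypochlorite at 0 °C.

**Step 4**
Reactants: 5 (3R,4R)-5-(benzyloxy)-3,4-epoxy-2,2-dimethyl-3,4-dihydro-2H-chromene-6-carbaldehyde
Product: 6 (3R)-5-(benzyloxy)-6-(hydroxymethyl)-2,2-dimethylchroman-3-ol
Conditions: LiAlH4, THF, 0 °C to rt
Reagents that add atoms: none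
Why: Hydride reduction in which LiAlH4 opens the epoxide by SN2 attack at the benzylic C4 (C3 is neopentyl), leaving the C3–O bond and thus the (R) configuration intact, and reduces the aldehyde to the benzylic alcohol in the same operation.

**Step 5**
Reactants: 6 (3R)-5-(benzyloxy)-6-(hydroxymethyl)-2,2-dimethylchroman-3-ol
Product: 7 (3R)-5-(benzyloxy)-3-hydroxy-2,2-dimethylchromane-6-carbaldehyde
Conditions: activated MnO2, CH2Cl2, rt
Reagents that add atoms: none
Why: Chemoselective MnO2 oxidation, which should convert the benzylic alcohol to the aldehyde and leave the saturated secondary alcohol untouched.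

**Step 6**
Reactants: 7 (3R)-5-(benzyloxy)-3-hydroxy-2,2-dimethylchromane-6-carbaldehyde; 8 1-[4-(benzyloxy)-2-hydroxyphenyl]ethan-1-one
Product: 9 (E)-1-[4-(benzyloxy)-2-hydroxyphenyl]-3-[(3R)-5-(benzyloxy)-3-hydroxy-2,2-dimethylchroman-6-yl]prop-2-en-1-one
Conditions: 50% aq KOH, EtOH, rt
Reagents that add atoms: none
Why: Claisen–Schmidt condensation of the methyl ketone enolate with the non-enolisable aldehyde, which should give the E enone, the ring A phenoxide keeping the 2'-hydroxychalcone from closing to the flavanone under the strongly basic conditions.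

**Step 7**
Reactants: 9 (E)-1-[4-(benzyloxy)-2-hydroxyphenyl]-3-[(3R)-5-(benzyloxy)-3-hydroxy-2,2-dimethylchroman-6-yl]prop-2-en-1-one
Product: 11 7-(benzyloxy)-3-[(3R)-5-(benzyloxy)-3-hydroxy-2,2-dimethylchroman-6-yl]-4H-chromen-4-one, via dimethyl acetal 10 (not isolated)
Conditions: Tl(NO3)3·3H2O, MeOH/CH(OMe)3, rt; then 10% aq HCl, MeOH, 60 °C
Reagents that add atoms: none
Why: Thallium-mediated oxidative rearrangement of a 2'-hydroxychalcone (methoxythallation, 1,2-shift of the electron-rich ring D aryl group from the β to the α carbon with loss of monovalent thallium, capture of the oxocarbenium ion by methanol as acetal 10) followed by acid-catalysed attack of the ring A phenol on the acetal carbon and loss of two molecules of methanol to close the 4-pyranone; the 2,4-dioxygenated migrating ring favours aryl shift over aurone formation, and the ring D phenol stays benzylated so that it cannot attack the acetal.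

**Step 8**
Reactants: 11 7-(benzyloxy)-3-[(3R)-5-(benzyloxy)-3-hydroxy-2,2-dimethylchroman-6-yl]-4H-chromen-4-one
Product: 12 3-[(3R)-3,5-dihydroxy-2,2-dimethylchroman-6-yl]-7-hydroxy-4H-chromen-4-one
Conditions: H2 (1 atm), 10% Pd/C, EtOAc/MeOH, rt, stopped after two equivalents of H2
Reagents that add atoms: none
Why: Catalytic hydrogenolysis of the two benzyl aryl ethers, placed before any alkene or alkyne is present and stopped early so that the chromone C2=C3 bond is kept.

**Step 9**
Reactants: 12 3-[(3R)-3,5-dihydroxy-2,2-dimethylchroman-6-yl]-7-hydroxy-4H-chromen-4-one; 13 3-chloro-3-methylbut-1-yne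
Product: 14 3-[(3R)-3,5-dihydroxy-2,2-dimethylchroman-6-yl]-7-[(2-methylbut-3-yn-2-yl)oxy]-4H-chromen-4-one
Conditions: K2CO3 (1.2 equiv), KI (cat.), CuI (cat.), acetone, 55 °C, argon
Reagents that add atoms: none
Why: Copper-assisted propargylic etherification with a tertiary propargylic chloride, expected at O7 because the 7-OH is a vinylogous carboxylic acid and the only hydroxyl ionised to a useful extent by K2CO3, whereas the 2'-OH is hydrogen-bonded to C4=O and flanked by two ortho substituents and the secondary alcohol is not deprotonated.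

**Step 10**
Reactants: 14 3-[(3R)-3,5-dihydroxy-2,2-dimethylchroman-6-yl]-7-[(2-methylbut-3-yn-2-yl)oxy]-4H-chromen-4-one
Product: 17 3-[(3R)-3,5-dihydroxy-2,2-dimethylchroman-6-yl]-8,8-dimethyl-4H,8H-pyrano[2,3-f]chromen-4-one, via allenylphenol 15 (not isolated), via ortho-quinone methide 16 (not isolated)
Conditions: N,N-diethylaniline, 190 °C, sealed tube, argon
Reagents that add atoms: none
Why: The ether undergoes an aromatic propargyl Claisen rearrangement, a [3,3]-sigmatropic shift that joins the terminal alkyne carbon to C8 of ring A and gives allenylphenol 15 after enolisation; a 1,5-hydrogen shift from O7–H to the central allene carbon gives ortho-quinone methide 16, and an oxa-6π electrocyclisation re-forms the O7–C(CH3)2 bond, so the only bond of 17 that is absent from 14 is C8–CH= and this bond closes the pyran ring. The closest known reaction type is the thermal conversion of aryl 1,1-dimethylpropargyl ethers into 2,2-dimethyl-2H-chromenes, well known for 7-oxygenated coumarins and chromones. The six-membered ring arises through a chair-like six-membered sigmatropic array followed by a thermally allowed disrotatory six-electron closure, the new carbon–carbon bond being endocyclic to the ring that forms. No stereocenter is created, and the remote ring D carbinol cannot ionise under neutral thermal conditions and should keep its (R) configuration. The selectivity needed is C8 over C6; the fused 4-pyranone secures it by giving the C7–C8 bond the higher double-bond character (like the C1–C2 bond of a 2-naphthyl ether), so that only C8 can complete the cyclic array, a bias the later pterocarpan stage would lack. Ring D cannot compete because its phenol carries no propargyl group and both carbons ortho to it are substituted.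

**Step 11**
Reactants: 17 3-[(3R)-3,5-dihydroxy-2,2-dimethylchroman-6-yl]-8,8-dimethyl-4H,8H-pyrano[2,3-f]chromen-4-one
Product: 20 the target (6aR,11aR)-pterocarpan carrying the 2,2-dimethyl-2H-pyran ring on C3/C4 of ring A and the (R)-3-hydroxy-2,2-dimethyldihydropyran ring on C9/C10 of ring D, via isoflavanone 18 (not isolated), via cis-isoflavan-4-ol 19 (not isolated)
Conditions: RuCl[(R,R)-TsDPEN](p-cymene) (5 mol %), HCO2H/Et3N (5:2), EtOAc, 40 °C; then conc. aq HCl, EtOH, 0 °C to rt
Reagents that add atoms: none
Why: Noyori-type asymmetric transfer hydrogenation with dynamic kinetic resolution followed by acid-mediated dehydrative ring closure: conjugate reduction gives isoflavanone 18, whose C3 epimers interconvert through the enol while the (R,R)-catalyst should reduce only the (3R) ketone, anti to the aryl group, to the cis (3R,4R) alcohol 19, and acid then ionises C4 to a cation stabilised by O1 and the para chromene oxygen, which the 2'-OH can capture only on the face that gives cis fusion, so that C6a (R) dictates C11a (R) whatever the C4 configuration.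

**Compound list**

1 | 2,4-dihydroxybenzaldehyde | O=Cc1ccc(O)cc1O | starting material
2 | 3-methylbut-2-enal | CC(C)=CC=O | starting material
3 | 5-hydroxy-2,2-dimethyl-2H-chromene-6-carbaldehyde | O=Cc1ccc2OC(C)(C)C=Cc2c1O | intermediate
4 | 5-(benzyloxy)-2,2-dimethyl-2H-chromene-6-carbaldehyde | O=Cc1ccc2OC(C)(C)C=Cc2c1OCc1ccccc1 | intermediate
5 | (3R,4R)-5-(benzyloxy)-3,4-epoxy-2,2-dimethyl-3,4-dihydro-2H-chromene-6-carbaldehyde | O=Cc1ccc2OC(C)(C)[C@@H]3O[C@@H]3c2c1OCc1ccccc1 | intermediate
6 | (3R)-5-(benzyloxy)-6-(hydroxymethyl)-2,2-dimethylchroman-3-ol | OCc1ccc2c(c1OCc1ccccc1)C[C@@H](O)C(C)(C)O2 | intermediate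
7 | (3R)-5-(benzyloxy)-3-hydroxy-2,2-dimethylchromane-6-carbaldehyde | O=Cc1ccc2c(c1OCc1ccccc1)C[C@@H](O)C(C)(C)O2 | intermediate
8 | 1-[4-(benzyloxy)-2-hydroxyphenyl]ethan-1-one | CC(=O)c1ccc(OCc2ccccc2)cc1O | starting material
9 | (E)-1-[4-(benzyloxy)-2-hydroxyphenyl]-3-[(3R)-5-(benzyloxy)-3-hydroxy-2,2-dimethylchroman-6-yl]prop-2-en-1-one | O=C(/C=C/c1ccc2c(c1OCc1ccccc1)C[C@@H](O)C(C)(C)O2)c1ccc(OCc2ccccc2)cc1O | intermediate
10 | 1-[4-(benzyloxy)-2-hydroxyphenyl]-2-[(3R)-5-(benzyloxy)-3-hydroxy-2,2-dimethylchroman-6-yl]-3,3-dimethoxypropan-1-one (both C2 epimers) | COC(OC)C(c1ccc2c(c1OCc1ccccc1)C[C@@H](O)C(C)(C)O2)C(=O)c1ccc(OCc2ccccc2)cc1O | intermediate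
11 | 7-(benzyloxy)-3-[(3R)-5-(benzyloxy)-3-hydroxy-2,2-dimethylchroman-6-yl]-4H-chromen-4-one | O=c1c(-c2ccc3c(c2OCc2ccccc2)C[C@@H](O)C(C)(C)O3)coc2cc(OCc3ccccc3)ccc12 | intermediate
12 | 3-[(3R)-3,5-dihydroxy-2,2-dimethylchroman-6-yl]-7-hydroxy-4H-chromen-4-one | O=c1c(-c2ccc3c(c2O)C[C@@H](O)C(C)(C)O3)coc2cc(O)ccc12 | intermediate
13 | 3-chloro-3-methylbut-1-yne | CC(C)(Cl)C#C | starting material
14 | 3-[(3R)-3,5-dihydroxy-2,2-dimethylchroman-6-yl]-7-[(2-methylbut-3-yn-2-yl)oxy]-4H-chromen-4-one | O=c1c(-c2ccc3c(c2O)C[C@@H](O)C(C)(C)O3)coc2cc(OC(C)(C)C#C)ccc12 | intermediate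
15 | 3-[(3R)-3,5-dihydroxy-2,2-dimethylchroman-6-yl]-7-hydroxy-8-(3-methylbuta-1,2-dien-1-yl)-4H-chromen-4-one | O=c1c(-c2ccc3c(c2O)C[C@@H](O)C(C)(C)O3)coc2c(C=C=C(C)C)c(O)ccc12 | intermediate
16 | (8Z)-3-[(3R)-3,5-dihydroxy-2,2-dimethylchroman-6-yl]-8-(3-methylbut-2-en-1-ylidene)-4H-chromene-4,7(8H)-dione | CC(C)=C/C=C1\C(=O)C=CC2=C1OC=C(c1ccc3c(c1O)C[C@@H](O)C(C)(C)O3)C2=O | intermediate
17 | 3-[(3R)-3,5-dihydroxy-2,2-dimethylchroman-6-yl]-8,8-dimethyl-4H,8H-pyrano[2,3-f]chromen-4-one | CC1(C)C=Cc2c(O1)ccc1c2occ(-c2ccc3c(c2O)C[C@@H](O)C(C)(C)O3)c1=O | intermediate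
18 | 3-[(3R)-3,5-dihydroxy-2,2-dimethylchroman-6-yl]-8,8-dimethyl-2,3-dihydro-4H,8H-pyrano[2,3-f]chromen-4-one (interconverting C3 epimers) | CC1(C)C=Cc2c(O1)ccc1c2OCC(c2ccc3c(c2O)C[C@@H](O)C(C)(C)O3)C1=O | intermediate
19 | (3R,4R)-3-[(3R)-3,5-dihydroxy-2,2-dimethylchroman-6-yl]-8,8-dimethyl-3,4-dihydro-2H,8H-pyrano[2,3-f]chromen-4-ol | CC1(C)C=Cc2c(O1)ccc1c2OC[C@@H](c2ccc3c(c2O)C[C@@H](O)C(C)(C)O3)[C@H]1O | intermediate
20 | target: (6aR,11aR)-pterocarpan with a 2,2-dimethyl-2H-pyran ring fused at C3/C4 (oxygen on C3) and an (R)-3-hydroxy-2,2-dimethyl-3,4-dihydro-2H-pyran ring fused at C9/C10 (oxygen on C9) | CC1(C)C=Cc2c(ccc3c2OC[C@H]2c4ccc5c(c4O[C@@H]32)C[C@@H](O)C(C)(C)O5)O1 | target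

**Step count and risks**

Total step count: 11. Longest linear sequence: 11 steps (1 to 20); compounds 2, 8 and 13 enter as purchased materials.

Steps most likely to fail:

Step 7. The oxidant may attack the electron-rich rings (over-oxidation or ring nitration), or the 2'-hydroxychalcone may cyclise to an aurone or flavanone faster than the aryl group migrates. The fallback sets out from 9: NaOAc in refluxing EtOH should close the chalcone by oxa-Michael addition to 7-(benzyloxy)-2-[(3R)-5-(benzyloxy)-3-hydroxy-2,2-dimethylchroman-6-yl]chroman-4-one F1. Treatment of this flavanone with the trivalent iodine reagent PhI(OH)OTs in MeCN at reflux should then bring about α-iodination and 2,3-migration of the electron-rich aryl group, which gives isoflavone 11 after loss of a proton. The fallback comes back to the route at 11.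

Step 11. Conjugate reduction of the vinylogous ester may stall, equilibration at C3 may be too slow for a clean dynamic resolution, or the acid used for ring closure may hydrate or open the chromene. The fallback sets out from 17: NaBH4 in EtOH/THF should reduce the isoflavone without stereocontrol to the isoflavan-4-ol stereoisomer mixture F2. Mild acid (AcOH, or BF3·OEt2 at 0 °C) should close each C3 epimer to its cis-fused pterocarpan only. Because of the ring D carbinol these two products are diastereomers, so 20 should be separable by chromatography from the (6aS,11aS) diastereomer F3. The fallback ends at 20.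

Step 9. Alkylation may occur at the wrong hydroxyl (2'-OH or the secondary alcohol), or the tertiary chloride may eliminate to the enyne before it substitutes. The fallback sets out from 12 and changes the way the pyran is built: heating 12 with 3-methylbut-2-enal 2 in pyridine at 140 °C should lead to attack of C8 on the enal, loss of water and oxa-6π closure, and so give 17 directly, without the ether 14. It is expected to be less efficient on this electron-poor phenol, which is why it is held in reserve. It makes no compound outside the list (none, F0) and comes back at 17.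

**Further compounds**

F1 | step 7 | 7-(benzyloxy)-2-[(3R)-5-(benzyloxy)-3-hydroxy-2,2-dimethylchroman-6-yl]chroman-4-one (both C2 epimers) | O=C1CC(c2ccc3c(c2OCc2ccccc2)C[C@@H](O)C(C)(C)O3)Oc2cc(OCc3ccccc3)ccc12
F2 | step 11 | 3-[(3R)-3,5-dihydroxy-2,2-dimethylchroman-6-yl]-8,8-dimethyl-3,4-dihydro-2H,8H-pyrano[2,3-f]chromen-4-ol (mixture of C3 and C4 stereoisomers) | CC1(C)C=Cc2c(O1)ccc1c2OCC(c2ccc3c(c2O)C[C@@H](O)C(C)(C)O3)C1O
F3 | step 11 | (6aS,11aS) diastereomer of 20 with the (R)-carbinol unchanged | CC1(C)C=Cc2c(ccc3c2OC[C@@H]2c4ccc5c(c4O[C@H]32)C[C@@H](O)C(C)(C)O5)O1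
F0 | step 9 | none | none
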